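## Retrosynthetic overview

1. The target is a 2,3-cis, 3,4-trans oxolane. It comes from the 2-aryl-3-(silyloxymethyl)-4-aroyl-2,5-dihydrofuran by copper hydride conjugate reduction (H to C3, anti to the C2 aryl group), equilibration of C4 and O-desilylation.
2. The dihydrofuran is disconnected at O1–C5 with O1 re-bonded to C3. This gives a 2-aryl oxirane (O1, C2, C3) whose C3 carries CH2OTBS and the enone arm C4(=C5H2)–C(=O)Ar. In the forward sense, catalytic LiI moves O1 from C3 to C5.
3. Feature exploited: in the ring O1–C2–C3–C4–C5 the carbinol carbon on C3 lies next to the C2–C3 edge. The ring oxygen can therefore first be placed on that edge as an oxirane by hydroxy-directed Sharpless epoxidation. The C4–C5 edge, held as an alkene conjugated to the aroyl group, then accepts O1 at C5 while C3 releases it.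
4. The oxirane comes from an (E)-dienone alcohol. That alcohol comes from a Stille coupling (C3–C4) of a (Z)-2-bromo-3-arylprop-2-en-1-ol with a 2-stannyl aryl vinyl ketone. Both partners are made from 3,4,5-trimethoxybenzaldehyde.
5. Ring order: the oxirane is formed first (step 7), then the five-membered ring (step 9). No other ring is built.

Key step: step 9

**Remarks**
- Ar = 3,4,5-trimethoxyphenyl. The labels O1, C2 (aryl), C3 (CH2OH), C4 (aroyl) and C5 (CH2) are kept for the same atoms in all precursors.
- The target SMILES reads as (2R,3R,4S) in this numbering: aryl and CH2OH are cis, CH2OH and aroyl are trans.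
- Assumption on the chemistry: the aroyl carbon is carried as the ketone from the alkynone onward. The primary allylic alcohol is then the only hydroxy group offered to titanium in step 7.
- Nucleophilic bases are avoided once the enone arm and the oxirane are in the same molecule.

## Route

Step 1
Reactants: 1 3,4,5-trimethoxybenzaldehyde; 2 ethyl (triphenyl-λ5-phosphanylidene)acetate
Product: 4 ethyl (Z)-2-bromo-3-(3,4,5-trimethoxyphenyl)prop-2-enoate, via bromo ylide 3 (not isolated)
Conditions: NBS (1 equiv to 2), CH2Cl2, −20 °C; then 1, rt to 40 °C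
Reagents that add atoms: N-bromosuccinimide, O=C1CCC(=O)N1Br
Why: NBS brominates the stabilised ylide and a Wittig olefination follows, in which the stabilised bromo ylide should place the aryl group trans to the ester, which is the Z bromoalkene.

Step 2
Reactants: 4 ethyl (Z)-2-bromo-3-(3,4,5-trimethoxyphenyl)prop-2-enoate
Product: 5 (Z)-2-bromo-3-(3,4,5-trimethoxyphenyl)prop-2-en-1-ol
Conditions: iBu2AlH (2.5 equiv), CH2Cl2, −78 to 0 °C; aq potassium sodium tartrate
Reagents that add atoms: none
Why: The iBu2AlH ester reduction should stop at the allylic alcohol and leave the vinylic C–Br bond and the alkene geometry untouched.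

Step 3
Reactants: 1 3,4,5-trimethoxybenzaldehyde; 6 ethynylmagnesium bromide
Product: 7 rac-1-(3,4,5-trimethoxyphenyl)prop-2-yn-1-ol
Conditions: THF, 0 °C to rt; aqueous work-up
Reagents that add atoms: none
Why: This is a Grignard 1,2-addition of an alkynyl nucleophile to a non-enolisable aldehyde, and the racemic carbinol centre is erased in step 4.

Step 4
Reactants: 7 rac-1-(3,4,5-trimethoxyphenyl)prop-2-yn-1-ol
Product: 8 1-(3,4,5-trimethoxyphenyl)prop-2-yn-1-one
Conditions: activated MnO2 (10 equiv), CH2Cl2, rt
Reagents that add atoms: none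
Why: MnO2 oxidation is selective for activated alcohols, and this benzylic and propargylic alcohol should give the alkynone under neutral conditions.

Step 5
Reactants: 8 1-(3,4,5-trimethoxyphenyl)prop-2-yn-1-one; 9 tributyltin hydride
Product: 10 2-(tributylstannyl)-1-(3,4,5-trimethoxyphenyl)prop-2-en-1-one
Conditions: Pd(PPh3)4 (2 mol %), THF, 0 °C, slow addition of 9
Reagents that add atoms: none
Why: In the palladium-catalysed syn hydrostannation of an alkynone the polarised triple bond directs hydrogen to the β carbon (C5) and tin to the α carbon (C4), and slow addition limits ditin formation.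

Step 6
Reactants: 5 (Z)-2-bromo-3-(3,4,5-trimethoxyphenyl)prop-2-en-1-ol; 10 2-(tributylstannyl)-1-(3,4,5-trimethoxyphenyl)prop-2-en-1-one
Product: 11 (3E)-3-(hydroxymethyl)-2-methylidene-1,4-bis(3,4,5-trimethoxyphenyl)but-3-en-1-one
Conditions: Pd(PPh3)4 (10 mol %), CuCl (5 equiv), LiCl (6 equiv), degassed DMSO, rt to 60 °C
Reagents that add atoms: none
Why: In this Stille cross-coupling CuCl converts the hindered 1-substituted vinylstannane into a more reactive vinylcopper species and suppresses cine substitution, while retention at the vinyl bromide keeps the aryl group cis to the new C3–C4 bond and trans to CH2OH.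

Step 7
Reactants: 11 (3E)-3-(hydroxymethyl)-2-methylidene-1,4-bis(3,4,5-trimethoxyphenyl)but-3-en-1-one
Product: 12 2-[(2S,3S)-2-(hydroxymethyl)-3-(3,4,5-trimethoxyphenyl)oxiran-2-yl]-1-(3,4,5-trimethoxyphenyl)prop-2-en-1-one
Conditions: Ti(OiPr)4 (0.2 equiv), L-(+)-diisopropyl tartrate (0.24 equiv), tBuOOH (2 equiv, decane), 4 Å MS, CH2Cl2, −20 °C
Reagents that add atoms: tert-butyl hydroperoxide, CC(C)(C)OO
Why: This is a Sharpless asymmetric epoxidation of an (E)-2-substituted cinnamyl-type alcohol (the class of (E)-2,3-diphenylprop-2-en-1-ol), in which the L-(+)-tartrate complex should deliver oxygen to the face that makes both oxirane carbons S and so sets the C2–O1 bond of the target, syn addition keeps the aryl group and enone arm cis, and the electron-poor C4=C5 bond is left alone.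

Step 8
Reactants: 12 2-[(2S,3S)-2-(hydroxymethyl)-3-(3,4,5-trimethoxyphenyl)oxiran-2-yl]-1-(3,4,5-trimethoxyphenyl)prop-2-en-1-one
Product: 13 2-[(2S,3S)-2-{[tert-butyl(dimethyl)silyl]oxymethyl}-3-(3,4,5-trimethoxyphenyl)oxiran-2-yl]-1-(3,4,5-trimethoxyphenyl)prop-2-en-1-one
Conditions: TBSOTf (1.1 equiv), 2,6-lutidine (2 equiv), CH2Cl2, −78 °C
Reagents that add atoms: tert-butyldimethylsilyl triflate, CC(C)(C)[Si](C)(C)OS(=O)(=O)C(F)(F)F
Why: O-silylation with a silyl triflate and a hindered, non-nucleophilic pyridine base is fast at −78 °C, so no amine can add to C5 and the oxirane should not be activated.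

Step 9
Reactants: 13 2-[(2S,3S)-2-{[tert-butyl(dimethyl)silyl]oxymethyl}-3-(3,4,5-trimethoxyphenyl)oxiran-2-yl]-1-(3,4,5-trimethoxyphenyl)prop-2-en-1-one
Product: 15 [(5S)-4-{[tert-butyl(dimethyl)silyl]oxymethyl}-5-(3,4,5-trimethoxyphenyl)-2,5-dihydrofuran-3-yl](3,4,5-trimethoxyphenyl)methanone, via lithium alkoxide allylic iodide 14 (not isolated)
Conditions: anhydrous LiI (20 mol %), THF, rt to 45 °C, dark
Reagents that add atoms: none
Why: Proposed new method: Li+ activates the aroyl oxygen and iodide adds to the unsubstituted enone terminus C5, the enolate so formed carries the oxirane oxygen on its β carbon C3 and expels it (E1cB, driven by release of ring strain) to give the C2 lithium alkoxide and primary allylic iodide 14, and the alkoxide then displaces iodide at C5, which forms O1–C5 and returns LiI. The closest known reaction types are the iodide and Lewis acid catalysed isomerisation of 3,4-epoxybut-1-ene to 2,5-dihydrofuran, the Cu(hfacac)2-catalysed ring expansion of vinyl oxiranes and the base-induced opening of β,γ-epoxy ketones to γ-hydroxy enones, but a vinyl arm that bears an acyl group has not been run under iodide catalysis. The five-membered ring O1–C2–C3–C4–C5 closes in the 5-exo-tet mode. No stereocentre is created, since C3 becomes sp2 and C2 keeps the configuration of step 7 because only the C3–O1 bond is cleaved and C2–O1 stays intact throughout. Ring closure is possible only from the isomer of 14 in which C2 and C5 sit on the same side of the new C3=C4 bond, and the oxirane should favour it, because during the opening C3–O1 stands perpendicular to the enolate plane while C2 with its cis aryl group lies nearly in that plane and turns towards the small CH2I group instead of the aryl-bearing enolate terminus; an alkoxide of the other geometry can go back to the enolate by 3-exo oxa-Michael addition, where C3–C4 is again a single bond. The step also needs iodide to choose C5 over benzylic C2 and the alkoxide to choose C5 over the ketone or the silyl group, which the soft unhindered enone terminus, the aprotic medium (benzylic opening stays reversible) and the fast irreversible displacement of a primary allylic iodide should secure.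

Step 10
Reactants: 15 [(5S)-4-{[tert-butyl(dimethyl)silyl]oxymethyl}-5-(3,4,5-trimethoxyphenyl)-2,5-dihydrofuran-3-yl](3,4,5-trimethoxyphenyl)methanone
Product: 18 [(3S,4R,5R)-4-{[tert-butyl(dimethyl)silyl]oxymethyl}-5-(3,4,5-trimethoxyphenyl)oxolan-3-yl](3,4,5-trimethoxyphenyl)methanone, via silyl enol ether 16 (not isolated), via all-cis ketone 17 (not isolated)
Conditions: (IPr)CuCl (5 mol %; IPr = 1,3-bis(2,6-diisopropylphenyl)imidazol-2-ylidene), NaOtBu (5 mol %), (EtO)2MeSiH (2 equiv), toluene, rt, 15 added last; then K2CO3, MeOH, 0 °C to rt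
Reagents that add atoms: none
Why: This is a copper hydride conjugate reduction (1,4-hydrosilylation) with a carbene-ligated catalyst of the kind known to reduce tetrasubstituted enones, in which Cu–H should add to C3 of the nearly flat dihydrofuran from the face opposite the C2 aryl group and so set C3 with CH2OTBS cis to aryl, the enolate is stored as silyl enol ether 16 so that the aryl ketone is not reduced further, and methanolysis first protonates C4 from the open face (17) before carbonate equilibrates this only acidic centre to the less crowded 3,4-trans ketone 18.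

Step 11
Reactants: 18 [(3S,4R,5R)-4-{[tert-butyl(dimethyl)silyl]oxymethyl}-5-(3,4,5-trimethoxyphenyl)oxolan-3-yl](3,4,5-trimethoxyphenyl)methanone
Product: 19 [(3S,4R,5R)-4-(hydroxymethyl)-5-(3,4,5-trimethoxyphenyl)oxolan-3-yl](3,4,5-trimethoxyphenyl)methanone (target)
Conditions: HF·pyridine, pyridine, THF, 0 °C to rt
Reagents that add atoms: none
Why: Fluoride-mediated cleavage of the primary silyl ether in a weakly acidic buffered medium should avoid enolisation at C4 and β-elimination of O1, so all three stereocentres are kept.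

## Compound list

1 | 3,4,5-trimethoxybenzaldehyde | O=Cc1cc(OC)c(OC)c(OC)c1 | starting material
2 | ethyl (triphenyl-λ5-phosphanylidene)acetate | CCOC(=O)C=P(c1ccccc1)(c1ccccc1)c1ccccc1 | starting material
3 | ethyl bromo(triphenyl-λ5-phosphanylidene)acetate (bromo ylide) | CCOC(=O)C(Br)=P(c1ccccc1)(c1ccccc1)c1ccccc1 | intermediate
4 | ethyl (Z)-2-bromo-3-(3,4,5-trimethoxyphenyl)prop-2-enoate | CCOC(=O)/C(Br)=C/c1cc(OC)c(OC)c(OC)c1 | intermediate
5 | (Z)-2-bromo-3-(3,4,5-trimethoxyphenyl)prop-2-en-1-ol | OC/C(Br)=C/c1cc(OC)c(OC)c(OC)c1 | intermediate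
6 | ethynylmagnesium bromide | C#C[Mg]Br | starting material
7 | rac-1-(3,4,5-trimethoxyphenyl)prop-2-yn-1-ol | C#CC(O)c1cc(OC)c(OC)c(OC)c1 | intermediate
8 | 1-(3,4,5-trimethoxyphenyl)prop-2-yn-1-one | C#CC(=O)c1cc(OC)c(OC)c(OC)c1 | intermediate
9 | tributyltin hydride | CCCC[SnH](CCCC)CCCC | starting material
10 | 2-(tributylstannyl)-1-(3,4,5-trimethoxyphenyl)prop-2-en-1-one | C=C(C(=O)c1cc(OC)c(OC)c(OC)c1)[Sn](CCCC)(CCCC)CCCC | intermediate
11 | (3E)-3-(hydroxymethyl)-2-methylidene-1,4-bis(3,4,5-trimethoxyphenyl)but-3-en-1-one (aryl trans to CH2OH, cis to the enone arm) | OC/C(=C/c1cc(OC)c(OC)c(OC)c1)C(=C)C(=O)c1cc(OC)c(OC)c(OC)c1 | intermediate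
12 | 2-[(2S,3S)-2-(hydroxymethyl)-3-(3,4,5-trimethoxyphenyl)oxiran-2-yl]-1-(3,4,5-trimethoxyphenyl)prop-2-en-1-one | C=C(C(=O)c1cc(OC)c(OC)c(OC)c1)[C@@]2(CO)O[C@H]2c3cc(OC)c(OC)c(OC)c3 | intermediate
13 | 2-[(2S,3S)-2-{[tert-butyl(dimethyl)silyl]oxymethyl}-3-(3,4,5-trimethoxyphenyl)oxiran-2-yl]-1-(3,4,5-trimethoxyphenyl)prop-2-en-1-one (key-step precursor) | C=C(C(=O)c1cc(OC)c(OC)c(OC)c1)[C@@]2(CO[Si](C)(C)C(C)(C)C)O[C@H]2c3cc(OC)c(OC)c(OC)c3 | intermediate
14 | lithium (1S,2Z)-2-{[tert-butyl(dimethyl)silyl]oxymethyl}-3-(iodomethyl)-4-oxo-1,4-bis(3,4,5-trimethoxyphenyl)but-2-en-1-olate | [Li+].[O-][C@@H](c1cc(OC)c(OC)c(OC)c1)/C(CO[Si](C)(C)C(C)(C)C)=C(\CI)C(=O)c1cc(OC)c(OC)c(OC)c1 | intermediate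
15 | [(5S)-4-{[tert-butyl(dimethyl)silyl]oxymethyl}-5-(3,4,5-trimethoxyphenyl)-2,5-dihydrofuran-3-yl](3,4,5-trimethoxyphenyl)methanone (key-step product) | COc1cc(C(=O)C2=C(CO[Si](C)(C)C(C)(C)C)[C@H](c3cc(OC)c(OC)c(OC)c3)OC2)cc(OC)c1OC | intermediate
16 | diethoxy(methyl)silyl enol ether: (2R,3R)-2-aryl-3-(TBSOCH2)-4-[aryl(diethoxymethylsilyloxy)methylidene]oxolane, enol ether geometry left open | CCO[Si](C)(OCC)OC(=C1CO[C@@H](c2cc(OC)c(OC)c(OC)c2)[C@H]1CO[Si](C)(C)C(C)(C)C)c3cc(OC)c(OC)c(OC)c3 | intermediate
17 | [(3R,4R,5R)-4-{[tert-butyl(dimethyl)silyl]oxymethyl}-5-(3,4,5-trimethoxyphenyl)oxolan-3-yl](3,4,5-trimethoxyphenyl)methanone (all-cis C4 epimer) | COc1cc(C(=O)[C@H]2CO[C@@H](c3cc(OC)c(OC)c(OC)c3)[C@H]2CO[Si](C)(C)C(C)(C)C)cc(OC)c1OC | intermediate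
18 | [(3S,4R,5R)-4-{[tert-butyl(dimethyl)silyl]oxymethyl}-5-(3,4,5-trimethoxyphenyl)oxolan-3-yl](3,4,5-trimethoxyphenyl)methanone (2,3-cis, 3,4-trans) | COc1cc(C(=O)[C@@H]2CO[C@@H](c3cc(OC)c(OC)c(OC)c3)[C@H]2CO[Si](C)(C)C(C)(C)C)cc(OC)c1OC | intermediate
19 | [(3S,4R,5R)-4-(hydroxymethyl)-5-(3,4,5-trimethoxyphenyl)oxolan-3-yl](3,4,5-trimethoxyphenyl)methanone | COc1cc(C(=O)[C@@H]2CO[C@@H](c3cc(OC)c(OC)c(OC)c3)[C@H]2CO)cc(OC)c1OC | target

## Step count

- Total step count: 11
- Longest linear sequence: 9 (steps 3 to 11, from 3,4,5-trimethoxybenzaldehyde)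

## Steps most likely to fail

**Step 9 (new method).**

What may go wrong:
- The oxirane may open with the C2 carbinol carbon trans to C5. The alkoxide then adds to the ketone or takes over the silyl group by a 1,4 oxygen-to-oxygen shift, and the catalyst is held back as a lithium alkoxide.
- Iodide may attack the benzylic carbon reversibly, with erosion of configuration.
- The alkoxide may deprotonate the product vinylogously at C2–H.

The fallback uses known chemistry, sets out from 13 and comes back at 15. It takes the acyl group out of play before the ring expansion. Luche reduction (NaBH4, CeCl3·7H2O, MeOH, −78 °C) should give the allylic alcohol F1 as a pair of carbinol epimers. TESCl and imidazole convert it into the triethylsilyl ether F2, an electron-neutral vinyl oxirane of the established substrate class. Cu(hfacac)2 (5 mol %, toluene, 110 to 150 °C) should expand it to the 2,5-dihydrofuran F3 under non-basic conditions with C2–O1 untouched. 2-Iodoxybenzoic acid in DMSO then cleaves the triethylsilyl ether beside the TBS ether and oxidises the freed alcohol to 15.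

**Step 10.**

What may go wrong:
- Hydride transfer to the fully substituted C3 may be slow. The phosphine hexamer [(Ph3P)CuH]6 is expected to be slower still.
- Carbonyl reduction may compete.
- The preference for the face anti to the aryl group may be insufficient.
- O1 may be lost by β-elimination during the carbonate treatment.

The fallback sets out from 15 and comes back at 17. It replaces hydride addition by heterogeneous hydrogenation (H2, 1 atm, Pd on carbon, EtOAc). Both hydrogens should arrive from the face opposite the C2 aryl group, which gives the all-cis ketone 17 directly. The K2CO3/MeOH equilibration of the main route then leads to 18.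

**Step 6.**

What may go wrong:
- Transmetalation of the electron-poor stannane may be sluggish.
- Protodestannylation or cine substitution may occur.
- The vinyl ketone may be lost by Michael-type addition or polymerisation at 60 °C.

The fallback sets out from 7 and 5 and comes back at 13. It carries the aroyl carbon as a protected carbinol until just before the key step. TESCl and imidazole give the triethylsilyl ether F4. α-Selective hydrostannation (Bu3SnH, Mo(CO)3(CNtBu)3 cat., THF, 55 °C) gives the 2-stannyl allylic ether F5. Stille coupling with 5 (Pd(PPh3)4, CuCl, LiCl, DMSO) gives the dienol F6, whose only free hydroxy group is the primary allylic one. Sharpless epoxidation with L-(+)-diisopropyl tartrate gives the epoxy alcohol F7 as a pair of carbinol epimers. TBSCl and imidazole give the bis-silyl ether F2. 2-Iodoxybenzoic acid in DMSO removes the triethylsilyl group, oxidises the alcohol and merges both epimers into 13.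

## Further compounds

F1 | step 9 | 2-[(2S,3S)-2-{[tert-butyl(dimethyl)silyl]oxymethyl}-3-(3,4,5-trimethoxyphenyl)oxiran-2-yl]-1-(3,4,5-trimethoxyphenyl)prop-2-en-1-ol, both carbinol epimers | C=C(C(O)c1cc(OC)c(OC)c(OC)c1)[C@@]2(CO[Si](C)(C)C(C)(C)C)O[C@H]2c3cc(OC)c(OC)c(OC)c3
F2 | step 9 | triethylsilyl ether of F1, both carbinol epimers | C=C(C(O[Si](CC)(CC)CC)c1cc(OC)c(OC)c(OC)c1)[C@@]2(CO[Si](C)(C)C(C)(C)C)O[C@H]2c3cc(OC)c(OC)c(OC)c3
F3 | step 9 | (2S)-2-aryl-3-(TBSOCH2)-4-[aryl(triethylsilyloxy)methyl]-2,5-dihydrofuran, both carbinol epimers | CC[Si](CC)(CC)OC(c1cc(OC)c(OC)c(OC)c1)C2=C(CO[Si](C)(C)C(C)(C)C)[C@H](c3cc(OC)c(OC)c(OC)c3)OC2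
F0 | step 10 | none | none
F4 | step 6 | rac-triethyl{[1-(3,4,5-trimethoxyphenyl)prop-2-yn-1-yl]oxy}silane | C#CC(O[Si](CC)(CC)CC)c1cc(OC)c(OC)c(OC)c1
F5 | step 6 | rac-triethyl{[2-(tributylstannyl)-1-(3,4,5-trimethoxyphenyl)prop-2-en-1-yl]oxy}silane | C=C([Sn](CCCC)(CCCC)CCCC)C(O[Si](CC)(CC)CC)c1cc(OC)c(OC)c(OC)c1
F6 | step 6 | rac-(2E)-3-methylidene-4-(triethylsilyloxy)-4-(3,4,5-trimethoxyphenyl)-2-[(3,4,5-trimethoxyphenyl)methylidene]butan-1-ol | OC/C(=C/c1cc(OC)c(OC)c(OC)c1)C(=C)C(O[Si](CC)(CC)CC)c1cc(OC)c(OC)c(OC)c1
F7 | step 6 | [(2S,3S)-2-{3-(triethylsilyloxy)-3-(3,4,5-trimethoxyphenyl)prop-1-en-2-yl}-3-(3,4,5-trimethoxyphenyl)oxiran-2-yl]methanol, both carbinol epimers | C=C(C(O[Si](CC)(CC)CC)c1cc(OC)c(OC)c(OC)c1)[C@@]2(CO)O[C@H]2c3cc(OC)c(OC)c(OC)c3
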